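**Retrosynthetic overview**

- The strategy rests on the E-configured C2=C3 alkene of the side chain (C1 = OCH2, C8 = terminal CH2). Its C3 methyl is cis to C1, the pattern left by syn methyl–aluminium addition to a terminal alkyne followed by retentive capture at the metal-bearing carbon.
- Key disconnections are C3–CH3 and C2–C1, both made in one flask from alkyne 6, Al(CH3)3 12 and aryloxymethyl chloride 11. No ring is formed in the route; both benzene rings are bought in 7.
- Alkyne 6 comes from (S)-epichlorohydrin (source of the C5 stereocentre), isopropenyl Grignard and lithium acetylide. Electrophile 11 comes from 2,4,6-trihydroxybenzophenone through its 4-O-methylthiomethyl ether.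
- The two phenols flanking the ketone are carried as bulky silyl ethers, not as chelating acetals. They shield the diaryl ketone from the alanate and allow one fluoride deprotection that spares the acid-labile allylic aryl ether and the isopropenyl group.

Key step: step 7

**Route**

Step 1
Reactants: 1 (S)-epichlorohydrin; 2 isopropenylmagnesium bromide
Product: 3 (S)-1-chloro-4-methylpent-4-en-2-ol
Conditions: CuI (10 mol %), THF, −40 → −20 °C; aq. NH4Cl
Reagents that add atoms: none
Why: Copper-catalysed Grignard opening of the epoxide (SN2 at the unsubstituted ring carbon, faster than chloride displacement at low temperature) should give the chlorohydrin without touching the stereocentre, so the S configuration of 1 is carried over; isolating 3 removes any epoxide from direct chloride displacement, which would lead to the wrong enantiomer.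

Step 2
Reactants: 3 (S)-1-chloro-4-methylpent-4-en-2-ol
Product: 5 (S)-6-methylhept-6-en-1-yn-4-ol, via (S)-2-(2-methylprop-2-enyl)oxirane 4 (not isolated)
Conditions: LiC≡CH·H2NCH2CH2NH2 (3 equiv), DMSO/THF, 0 °C → rt; H2O
Reagents that add atoms: lithium acetylide–ethylenediamine complex, [Li]C#C.NCCN
Why: The first equivalent of acetylide deprotonates the chlorohydrin, the alkoxide closes to epoxide 4 by intramolecular Williamson displacement, and a further equivalent opens 4 at its CH2 terminus (SN2 alkynylation of a terminal epoxide), so the carbinol carbon is never a reaction site and stays S.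

Step 3
Reactants: 5 (S)-6-methylhept-6-en-1-yn-4-ol
Product: 6 (S)-tert-butyldimethyl[(6-methylhept-6-en-1-yn-4-yl)oxy]silane
Conditions: TBSCl (1.2 equiv), imidazole (2.5 equiv), DMF, rt
Reagents that add atoms: tert-butyldimethylsilyl chloride, CC(C)(C)[Si](C)(C)Cl
Why: Standard silylation of a secondary alcohol (TBSCl/imidazole) masks the hydroxyl, which would otherwise consume organoaluminium reagent and be O-alkylated in the key step.

Step 4
Reactants: 7 2,4,6-trihydroxybenzophenone; 8 chloromethyl methyl sulfide
Product: 9 [2,6-dihydroxy-4-(methylsulfanylmethoxy)phenyl](phenyl)methanone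
Conditions: K2CO3 (1.05 equiv), DMF, 0 °C → rt
Reagents that add atoms: none
Why: The 4-OH, para to the carbonyl and the only hydroxyl not hydrogen-bonded to it, is the most acidic, so one equivalent of carbonate gives the 4-phenoxide, which should undergo Williamson O-alkylation with the α-chloro sulfide while the two chelated ortho hydroxyls stay protonated.

Step 5
Reactants: 9 [2,6-dihydroxy-4-(methylsulfanylmethoxy)phenyl](phenyl)methanone
Product: 10 [2,6-bis(tert-butyldimethylsilyloxy)-4-(methylsulfanylmethoxy)phenyl](phenyl)methanone
Conditions: TBSCl (3 equiv), imidazole (6 equiv), DMAP (0.1 equiv), DMF, rt → 45 °C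
Reagents that add atoms: tert-butyldimethylsilyl chloride, CC(C)(C)[Si](C)(C)Cl
Why: Imidazole/DMAP-promoted silylation of both hydrogen-bonded phenols should give the bis-silyl ether, whose bulky ortho groups twist and shield the ketone and bring no acidic proton or chelating acetal oxygen into the organoaluminium step.

Step 6
Reactants: 10 [2,6-bis(tert-butyldimethylsilyloxy)-4-(methylsulfanylmethoxy)phenyl](phenyl)methanone
Product: 11 [2,6-bis(tert-butyldimethylsilyloxy)-4-(chloromethoxy)phenyl](phenyl)methanone
Conditions: SO2Cl2 (1.05 equiv), cyclohexene (2 equiv), CH2Cl2, −78 → 0 °C; volatiles removed under high vacuum, crude 11 used at once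
Reagents that add atoms: sulfuryl chloride, O=S(=O)(Cl)Cl
Why: Sulfuryl chloride chlorinates the sulfide sulfur far faster than the arene and the chlorosulfonium ion fragments to the aryloxymethyl chloride and CH3SCl (the established conversion of methylthiomethyl ethers into chloromethyl ethers), with cyclohexene trapping the sulfenyl chloride before it can attack the electron-rich ring.

Step 7
Reactants: 6 (S)-tert-butyldimethyl[(6-methylhept-6-en-1-yn-4-yl)oxy]silane; 12 trimethylaluminium; 11 [2,6-bis(tert-butyldimethylsilyloxy)-4-(chloromethoxy)phenyl](phenyl)methanone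
Product: 15 [2,6-bis(tert-butyldimethylsilyloxy)-4-{[(2E,5S)-5-(tert-butyldimethylsilyloxy)-3,7-dimethylocta-2,7-dien-1-yl]oxy}phenyl](phenyl)methanone, via alkenyldimethylalane 13 (not isolated), via lithium alkenylbutyldimethylalanate 14 (not isolated)
Conditions: 6 (1.0 equiv), Al(CH3)3 (2.5 equiv), Cp2ZrCl2 (0.25 equiv), CH2Cl2, 0 °C → rt; volatiles removed in vacuo; n-BuLi (1.0 equiv), THF/hexane, −78 → 0 °C; 11 (0.7 equiv) in THF, −78 → 0 °C; H2O
Reagents that add atoms: none
Why: Cp2ZrCl2-catalysed methylalumination adds CH3 and Al syn across the terminal alkyne of 6, CH3 to the internal carbon (C3) and Al to the terminus (C2), to give alkenylalane 13; n-BuLi turns it into the nucleophilic alanate 14, whose alkenyl group displaces chloride from the α-chloro ether 11 with retention at the sp2 carbon and so forms C2–C1. The closest known reaction type is zirconium-catalysed carboalumination of a terminal alkyne followed by alkylation of the alkenylalanate with chloromethyl methyl ether or paraformaldehyde; an aryl chloromethyl ether is an electrophile of the same class. No ring is closed and no stereocentre is created: the E geometry (C3 methyl cis to C1) follows from syn addition plus retentive substitution, and the S centre at C5 is a spectator. Regioselectivity comes from the terminal alkyne, and the 1,1-disubstituted C7=C8 alkene and the silyl ethers are inert to the Zr/Al reagent. The step needs attack at CH2Cl and not at the diaryl ketone, which is secured by the two ortho silyloxy groups that twist and shield the carbonyl, by stripping excess Al(CH3)3 before ate formation, by keeping n-BuLi at no more than one equivalent per aluminium so that no free alkyllithium remains, and by using the reactive α-chloro ether as the limiting component at low temperature.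

Step 8
Reactants: 15 [2,6-bis(tert-butyldimethylsilyloxy)-4-{[(2E,5S)-5-(tert-butyldimethylsilyloxy)-3,7-dimethylocta-2,7-dien-1-yl]oxy}phenyl](phenyl)methanone
Product: 16 [2,6-dihydroxy-4-{[(2E,5S)-5-hydroxy-3,7-dimethylocta-2,7-dien-1-yl]oxy}phenyl](phenyl)methanone
Conditions: Bu4NF (4 equiv), AcOH (4 equiv), THF, 0 °C → rt
Reagents that add atoms: none
Why: Fluoride-induced desilylation (Si–F bond formation) should cleave the two aryl silyl ethers quickly and the secondary alkyl silyl ether more slowly, and the acetic acid buffer keeps the medium near neutral so that the allylic aryl ether, the isopropenyl group and the C5 stereocentre are untouched.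

**Compound list**

1 | (S)-epichlorohydrin | ClC[C@@H]1CO1 | starting material
2 | isopropenylmagnesium bromide | C=C(C)[Mg]Br | starting material
3 | (S)-1-chloro-4-methylpent-4-en-2-ol | ClC[C@@H](O)CC(C)=C | intermediate
4 | (S)-2-(2-methylprop-2-enyl)oxirane (formed in the flask, not isolated) | C=C(C)C[C@H]1CO1 | intermediate
5 | (S)-6-methylhept-6-en-1-yn-4-ol | C=C(C)C[C@H](O)CC#C | intermediate
6 | (S)-tert-butyldimethyl[(6-methylhept-6-en-1-yn-4-yl)oxy]silane | C=C(C)C[C@H](O[Si](C)(C)C(C)(C)C)CC#C | intermediate
7 | 2,4,6-trihydroxybenzophenone | O=C(c1ccccc1)c1c(O)cc(O)cc1O | starting material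
8 | chloromethyl methyl sulfide | CSCCl | starting material
9 | [2,6-dihydroxy-4-(methylsulfanylmethoxy)phenyl](phenyl)methanone | CSCOc1cc(O)c(C(=O)c2ccccc2)c(O)c1 | intermediate
10 | [2,6-bis(tert-butyldimethylsilyloxy)-4-(methylsulfanylmethoxy)phenyl](phenyl)methanone | CSCOc1cc(O[Si](C)(C)C(C)(C)C)c(C(=O)c2ccccc2)c(O[Si](C)(C)C(C)(C)C)c1 | intermediate
11 | [2,6-bis(tert-butyldimethylsilyloxy)-4-(chloromethoxy)phenyl](phenyl)methanone | ClCOc1cc(O[Si](C)(C)C(C)(C)C)c(C(=O)c2ccccc2)c(O[Si](C)(C)C(C)(C)C)c1 | intermediate
12 | trimethylaluminium | C[Al](C)C | starting material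
13 | dimethyl[(1E,4S)-4-(tert-butyldimethylsilyloxy)-2,6-dimethylhepta-1,6-dien-1-yl]alane (formed in the flask, not isolated) | C=C(C)C[C@H](O[Si](C)(C)C(C)(C)C)C/C(C)=C/[Al](C)C | intermediate
14 | lithium butyl[(1E,4S)-4-(tert-butyldimethylsilyloxy)-2,6-dimethylhepta-1,6-dien-1-yl]dimethylalanate (formed in the flask, not isolated) | C=C(C)C[C@H](O[Si](C)(C)C(C)(C)C)C/C(C)=C/[Al-](C)(C)CCCC.[Li+] | intermediate
15 | [2,6-bis(tert-butyldimethylsilyloxy)-4-{[(2E,5S)-5-(tert-butyldimethylsilyloxy)-3,7-dimethylocta-2,7-dien-1-yl]oxy}phenyl](phenyl)methanone | C=C(C)C[C@H](O[Si](C)(C)C(C)(C)C)C/C(C)=C/COc1cc(O[Si](C)(C)C(C)(C)C)c(C(=O)c2ccccc2)c(O[Si](C)(C)C(C)(C)C)c1 | intermediate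
16 | [2,6-dihydroxy-4-{[(2E,5S)-5-hydroxy-3,7-dimethylocta-2,7-dien-1-yl]oxy}phenyl](phenyl)methanone | C=C(C)C[C@H](O)C/C(C)=C/COc1cc(O)c(C(=O)c2ccccc2)c(O)c1 | target

**Step count**

Total steps: 8. Longest linear sequence: 5 steps (1 → 2 → 3 → 7 → 8; the arene branch 4 → 5 → 6 → 7 → 8 is equally long).

**Steps most likely to fail**

Step 7. The alanate may transfer its alkenyl, methyl or butyl group to the diaryl ketone. Substitution at the aryloxymethyl chloride, which ionises less readily than an alkoxymethyl chloride, may be slow. The α-chloro ether may also hydrolyse before it is coupled. The fallback sets out from 6 and comes back to the route at 16. Alanate 14 is made as in step 7 and quenched with paraformaldehyde, the established hydroxymethylation of alkenylalanates, to give the allylic alcohol (2E,5S)-5-(tert-butyldimethylsilyloxy)-3,7-dimethylocta-2,7-dien-1-ol F1. Mitsunobu etherification of F1 with 7 (PPh3, diisopropyl azodicarboxylate, THF, 0 °C) should engage only the non-chelated, most acidic 4-OH and give [2,6-dihydroxy-4-{[(2E,5S)-5-(tert-butyldimethylsilyloxy)-3,7-dimethylocta-2,7-dien-1-yl]oxy}phenyl](phenyl)methanone F2. Desilylation of F2 with Bu4NF/AcOH in THF would then give 16. The C1–O bond is made last here, and no chloromethyl ether or protected ketone is needed.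

Step 4. Alkylation may continue at a chelated ortho hydroxyl, or the electrophile may attack a ring carbon of the phloroglucinol nucleus. The fallback sets out from 7 and comes back at 10, bypassing 9 and step 5. Exhaustive silylation (TBSCl, imidazole, DMF) would give [2,4,6-tris(tert-butyldimethylsilyloxy)phenyl](phenyl)methanone F3. Brief treatment with K2CO3 in MeOH/THF at −10 °C should cleave first the 4-O-silyl ether, the only one not flanked by the benzoyl group and the one para to the carbonyl, to give [2,6-bis(tert-butyldimethylsilyloxy)-4-hydroxyphenyl](phenyl)methanone F4. The single free phenol of F4 is then alkylated with 8 (NaH, DMF, 0 °C) to give 10.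

Step 5. The second silylation, next to the benzoyl group and an existing silyl ether, may stall, or an ortho silyl ether may be lost on purification. The fallback sets out from 9 and comes back at 16. Acetal protection (NaH, CH3OCH2Cl, DMF) would give [2,6-bis(methoxymethoxy)-4-(methylsulfanylmethoxy)phenyl](phenyl)methanone F5. SO2Cl2/cyclohexene as in step 6 would give [4-(chloromethoxy)-2,6-bis(methoxymethoxy)phenyl](phenyl)methanone F6. Coupling of F6 with alanate 14 as in step 7 would give [4-{[(2E,5S)-5-(tert-butyldimethylsilyloxy)-3,7-dimethylocta-2,7-dien-1-yl]oxy}-2,6-bis(methoxymethoxy)phenyl](phenyl)methanone F7. Dilute HCl in MeOH at rt would remove the silyl ether and both acetals of F7 to give 16. This variant gives up the steric shielding of the ketone and needs a carefully timed acid step to spare the allylic aryl ether.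

**Further compounds**

F1 | step 7 | (2E,5S)-5-(tert-butyldimethylsilyloxy)-3,7-dimethylocta-2,7-dien-1-ol | C=C(C)C[C@H](O[Si](C)(C)C(C)(C)C)C/C(C)=C/CO
F2 | step 7 | [2,6-dihydroxy-4-{[(2E,5S)-5-(tert-butyldimethylsilyloxy)-3,7-dimethylocta-2,7-dien-1-yl]oxy}phenyl](phenyl)methanone | C=C(C)C[C@H](O[Si](C)(C)C(C)(C)C)C/C(C)=C/COc1cc(O)c(C(=O)c2ccccc2)c(O)c1
F3 | step 4 | [2,4,6-tris(tert-butyldimethylsilyloxy)phenyl](phenyl)methanone | CC(C)(C)[Si](C)(C)Oc1cc(O[Si](C)(C)C(C)(C)C)c(C(=O)c2ccccc2)c(O[Si](C)(C)C(C)(C)C)c1
F4 | step 4 | [2,6-bis(tert-butyldimethylsilyloxy)-4-hydroxyphenyl](phenyl)methanone | Oc1cc(O[Si](C)(C)C(C)(C)C)c(C(=O)c2ccccc2)c(O[Si](C)(C)C(C)(C)C)c1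
F5 | step 5 | [2,6-bis(methoxymethoxy)-4-(methylsulfanylmethoxy)phenyl](phenyl)methanone | CSCOc1cc(OCOC)c(C(=O)c2ccccc2)c(OCOC)c1
F6 | step 5 | [4-(chloromethoxy)-2,6-bis(methoxymethoxy)phenyl](phenyl)methanone | ClCOc1cc(OCOC)c(C(=O)c2ccccc2)c(OCOC)c1
F7 | step 5 | [4-{[(2E,5S)-5-(tert-butyldimethylsilyloxy)-3,7-dimethylocta-2,7-dien-1-yl]oxy}-2,6-bis(methoxymethoxy)phenyl](phenyl)methanone | C=C(C)C[C@H](O[Si](C)(C)C(C)(C)C)C/C(C)=C/COc1cc(OCOC)c(C(=O)c2ccccc2)c(OCOC)c1
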